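**Remark on the chemistry:** the biaryl axis of the target is not assigned and is treated as configurationally unspecified. Aldehydes 7 and 14 are taken as purchased; each is otherwise one O-benzylation away from 3-bromo-4-hydroxybenzaldehyde or vanillin.

## Analysis of the target

Target 21 is a carbon–carbon linked biflavone. A chrysoeriol unit (5,7-dihydroxy-2-(4-hydroxy-3-methoxyphenyl)chromen-4-one) is joined through C8 of its ring A to C3' of ring B of an apigenin unit, which is the amentoflavone connectivity with one extra methoxy group. It holds two 2-arylchromen-4-one systems (six rings), six free phenols and one aryl methyl ether, and it has no stereocentre. The biaryl bond carries three ortho oxygens and one hydrogen.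

The sensitive features are the electron-rich phloroglucinol-type rings, which are easily oxidised or substituted at C6 and C8. The pyranones open when strong bases or nucleophiles attack C2. A 5-hydroxyflavone can also exchange an 8-substituent for a 6-substituent by ring opening and reclosure in hot strong acid.

The synthesis is hard for three reasons. The biaryl bond between two electron-rich rings is hindered. The two halves are nearly identical and differ only in the methoxy group, so each must come from its own protected building block. The oxygen at C8a must stay distinguishable from the oxygen at C5 of the chrysoeriol ring A, or the 8-linkage cannot be told from the 6-linkage.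

The strategy rests on the chain C4a–C4(=O)–C3H=C2(O1)–C1' of the chrysoeriol unit. This is a 1,3-dioxygenated three-carbon chain between ring A and the methoxylated ring B. A 3,5-diarylisoxazole holds the same carbons at the same oxidation level, with isoxazole C3, C4 and C5 becoming flavone C4, C3 and C2. The isoxazole C3–C4 bond, which is the flavone C4–C3 bond, is the bond a nitrile oxide/alkyne cycloaddition makes.

## Retrosynthetic reasoning

**21 from 20.** All six phenols are masked as benzyl ethers, so the last step is a single hydrogenolysis. Benzyl is chosen because it survives base, palladium coupling, hypervalent iodine and dilute acid. The only methyl ether in the route is the one that stays in the target.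

**20 from 18 (through 19).** The O1–C2 bond of the chrysoeriol pyranone is cut and the C4 carbonyl is traced back to an enamine carbon. This gives enaminone 18, in which the C8a oxygen carries a methoxymethyl group and the C5 oxygen a benzyl group. Only the acid-labile acetal falls in the forward step, so only the C8a oxygen can close the ring and the 8-linkage is secured.

**18 from 17.** The N–O bond is reconnected. Isoxazole 17 is an aromatic, unreactive form of the 1,3-dicarbonyl chain, and it can pass through purification before a reductive cleavage opens it.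

**17 from 13 and 15 (through 16).** The flavone C3–C4 bond and the isoxazole C5–O bond are cut in one retro-[3+2] step. The cut is placed here because it divides the molecule into a large biaryl half that already contains the complete apigenin unit and the hindered axis, and a small alkyne 15 that can be used in excess. The forward reaction runs under neutral conditions. Its regiochemistry with a terminal alkyne is dependable. The two oxygens ortho to the dipole carbon in 16 keep the nitrile oxide from dimerising. The forward step must oxidise oxime 13 without touching the electron-rich rings and must add the dipole to 15 faster than it decays.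

**13 from 12.** The oxime is traced back to the aldehyde. The forward condensation must select the formyl group over the chromenone carbonyl.

**12 from 4 and 11.** The biaryl bond C8–C3' is cut. The iodine is put on the ring A aldehyde and the boron on the apigenin unit, because a boronate flanked by two alkoxy groups would lose boron too easily. The forward Suzuki coupling has to make a biaryl with three ortho substituents.

**4 from 3, 2 and 1.** The acetal is removed, then the iodine, then the two benzyl groups. The free chelated phenol of 2 is what directs iodination to C3, and the same phenol later becomes the C8a oxygen, so one hydroxyl sets both regiochemical questions.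

**11 from 10, 8 (through 9), 6 and 7, and 6 from 5.** The boronate comes from bromide 10. The pyranone of 10 is opened to chalcone 8, and 8 is cut at its C=C bond into ketone 6 and aldehyde 7. The apigenin unit is thereby finished before the coupling and needs no later attention.

**15 from 14.** The alkyne is a one-carbon homologue of aldehyde 14.

## Alternatives that were turned down

**Alternative 1: benzannulation that builds the chrysoeriol ring A.**
- **Disconnection:** ring A is taken apart at C8–C8a, C6–C7 and C4a–C8a into a four-carbon piece from 3-ethoxycyclobut-2-en-1-one A1 and the two alkyne carbons of aryl siloxyalkyne A2. The biaryl bond is already present as the aryl–alkyne bond.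
- **Forward key step:** heating A1 with A2 should open the cyclobutenone to an ethoxy vinylketene. A [2+2] addition, a second four-electron opening and a six-electron closure would then give phenol A3, with a free hydroxyl at the future C8a, a silyl ether at C7 and an ethyl ether at C5.
- **For it:** no hindered cross-coupling and no arene halogenation with a site-selectivity question are needed. On this point it is stronger than the chosen route. The three ring A oxygens also come out differentiated.
- **Against it:** A3 is far from the target. C4a still lacks its carbon, and acylation there competes with C6. Both pyranones and the whole apigenin unit remain to be built from the acetal. The C5 ethyl ether must later be cleaved beside the aryl methyl ether. A2 needs a multistep ynolate-type preparation and can rearrange thermally to a silylketene.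
- **Comparison:** the step count after the key step is clearly higher. The chosen strategy accepts one hindered but standard Suzuki coupling and in exchange brings in a finished apigenin unit and needs only one late ring construction.

**Alternative 2: pyrone Diels–Alder that grows the apigenin ring B on C8.**
- **Disconnection:** the central benzene ring is cut at C2'–C3' and C4'–C5' into methyl coumalate A4 and the siloxyalkyne carbons of the 8-alkynylated chrysoeriol tribenzyl ether A5.
- **Forward key step:** an inverse-demand [4+2] addition of A5 to A4, followed by cycloreversion that expels the lactone bridge, should give benzoate A6 with the flavone ortho to the siloxy group and para-related to the ester.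
- **For it:** the hindered biaryl arises by ring construction with polarity-controlled regiochemistry, and the ester is a handle for the second pyranone. On the axis it is again stronger than a cross-coupling.
- **Against it:** the difficulty moves into the precursor. A5 is an ynol silyl ether on C8 of a complete flavone. The strongly basic ynolate or acetylide-oxidation chemistry that makes such groups would attack C2 and the carbonyl of the chromenone. An 8-selective functionalisation of a chrysoeriol ether is also needed. After the key step the ester must be converted to the chromenone by hydrolysis, O-aroylation of 6, acyl migration and cyclodehydration. The temperature that the pyrone needs works against the thermal lability of the siloxyalkyne.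
- **Comparison:** both routes build one flavone late. The chosen one does it in four mild operations from an aldehyde and reaches its precursor by routine reactions.

**Alternative 3: twofold intramolecular ester Wittig reaction.**
- **Disconnection:** both C2=C3 bonds are cut at once, which leads back to bis(acylphosphorane) diester A7.
- **Forward key step:** on heating, each ylide carbon should attack the neighbouring aryl ester carbonyl and close both pyranones with loss of the phosphine oxide. The product is hexabenzyl ether A8, which is the same compound as 20.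
- **For it:** one neutral thermal step delivers the protected biflavone, where the chosen route needs three steps from the isoxazole. The regiochemistry is fixed by which oxygen carries the aroyl group. No hydroxylamine or N–O reduction comes near a chromenone. On end-game economy it is stronger.
- **Against it:** A7 is hard to reach. It needs a biaryl with two phenacyl ylides and two different aryl esters. That means alpha-halogenation of two very electron-rich aryl ketones, where ring halogenation competes. It also means O-aroylation of two hindered, chelated phenols, and ylide formation under base, where acyl migration to carbon is a known escape. The hindered biaryl coupling is still required, now on more heavily functionalised partners. Stabilised ylides add to esters only at high temperature.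
- **Comparison:** the chosen strategy gives up the one-step end-game in exchange for a precursor reached in nine routine steps spread over three fragments. The bond-forming step is intermolecular and can be driven by an excess of a cheap alkyne.

Key step: step 11

## Route

Step 1
Reactants: 1 2,4,6-trihydroxybenzaldehyde
Product: 2 4,6-bis(benzyloxy)-2-hydroxybenzaldehyde
Conditions: BnBr (2.1 equiv), K2CO3, DMF, 0 °C to rt
Reagents that add atoms: benzyl bromide, BrCc1ccccc1
Why: Williamson etherification; the 4-hydroxyl and one ortho hydroxyl are alkylated, while the remaining ortho hydroxyl is hydrogen-bonded to the formyl group, is the least nucleophilic and should stay free.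

Step 2
Reactants: 2 4,6-bis(benzyloxy)-2-hydroxybenzaldehyde
Product: 3 4,6-bis(benzyloxy)-2-hydroxy-3-iodobenzaldehyde
Conditions: BnMe3N·ICl2 (1.05 equiv), NaHCO3, CH2Cl2/MeOH, rt
Reagents that add atoms: benzyltrimethylammonium dichloroiodate, C[N+](C)(C)Cc1ccccc1.Cl[I-]Cl
Why: Electrophilic aromatic iodination of a chelated phenol; attack ortho to the free hydroxyl at C3 should be preferred over C5, which lies between two benzyloxy groups and is the more crowded site.

Step 3
Reactants: 3 4,6-bis(benzyloxy)-2-hydroxy-3-iodobenzaldehyde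
Product: 4 4,6-bis(benzyloxy)-3-iodo-2-(methoxymethoxy)benzaldehyde
Conditions: NaH, MOMCl, DMF, 0 °C to rt
Reagents that add atoms: chloromethyl methyl ether, COCCl
Why: O-alkylation of the sodium phenoxide; irreversible deprotonation overcomes the chelation and the flanking groups, and the acetal is the one acid-labile group that later distinguishes the C8a oxygen from the benzylated C5 oxygen.

Step 4
Reactants: 5 2,4,6-trihydroxyacetophenone
Product: 6 1-[2,4-bis(benzyloxy)-6-hydroxyphenyl]ethan-1-one
Conditions: BnBr (2.1 equiv), K2CO3, DMF, rt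
Reagents that add atoms: benzyl bromide, BrCc1ccccc1
Why: Williamson etherification with the same chelation-based selectivity as in step 1; the hydroxyl hydrogen-bonded to the acetyl group remains.

Step 5
Reactants: 6 1-[2,4-bis(benzyloxy)-6-hydroxyphenyl]ethan-1-one; 7 4-(benzyloxy)-3-bromobenzaldehyde
Product: 8 (E)-1-[2,4-bis(benzyloxy)-6-hydroxyphenyl]-3-[4-(benzyloxy)-3-bromophenyl]prop-2-en-1-one
Conditions: KOH (aq.), EtOH/THF, rt
Reagents that add atoms: none
Why: Claisen–Schmidt condensation; the enolate of the methyl ketone adds to the non-enolisable aldehyde and dehydration gives the conjugated E-chalcone.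

Step 6
Reactants: 8 (E)-1-[2,4-bis(benzyloxy)-6-hydroxyphenyl]-3-[4-(benzyloxy)-3-bromophenyl]prop-2-en-1-one
Product: 10 5,7-bis(benzyloxy)-2-[4-(benzyloxy)-3-bromophenyl]-4H-chromen-4-one, via racemic flavanone 9 (not isolated)
Conditions: I2 (10 mol %), DMSO, 130 °C
Reagents that add atoms: none
Why: Oxidative cyclisation of a 2'-hydroxychalcone; oxa-Michael closure gives flavanone 9, alpha-iodination and loss of HI give the flavone, and DMSO reoxidises the iodide.

Step 7
Reactants: 10 5,7-bis(benzyloxy)-2-[4-(benzyloxy)-3-bromophenyl]-4H-chromen-4-one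
Product: 11 5,7-bis(benzyloxy)-2-[4-(benzyloxy)-3-(4,4,5,5-tetramethyl-1,3,2-dioxaborolan-2-yl)phenyl]-4H-chromen-4-one
Conditions: B2pin2, PdCl2(dppf) (5 mol %), KOAc, 1,4-dioxane, 90 °C
Reagents that add atoms: bis(pinacolato)diboron, CC1(C)OB(B2OC(C)(C)C(C)(C)O2)OC1(C)C
Why: Miyaura borylation of an aryl bromide; the weak acetate base does not harm the chromenone and does not promote coupling of the product with unreacted bromide.

Step 8
Reactants: 4 4,6-bis(benzyloxy)-3-iodo-2-(methoxymethoxy)benzaldehyde; 11 5,7-bis(benzyloxy)-2-[4-(benzyloxy)-3-(4,4,5,5-tetramethyl-1,3,2-dioxaborolan-2-yl)phenyl]-4H-chromen-4-one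
Product: 12 4,6-bis(benzyloxy)-3-{2-(benzyloxy)-5-[5,7-bis(benzyloxy)-4-oxo-4H-chromen-2-yl]phenyl}-2-(methoxymethoxy)benzaldehyde
Conditions: Pd(OAc)2 (5 mol %), SPhos (10 mol %), K3PO4, toluene/H2O (10:1), 90 °C
Reagents that add atoms: none
Why: Suzuki–Miyaura coupling; the iodide undergoes oxidative addition readily, and the bulky electron-rich biarylphosphine is the ligand type suited to reductive elimination of biaryls with three ortho substituents.

Step 9
Reactants: 12 4,6-bis(benzyloxy)-3-{2-(benzyloxy)-5-[5,7-bis(benzyloxy)-4-oxo-4H-chromen-2-yl]phenyl}-2-(methoxymethoxy)benzaldehyde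
Product: 13 (E)-4,6-bis(benzyloxy)-3-{2-(benzyloxy)-5-[5,7-bis(benzyloxy)-4-oxo-4H-chromen-2-yl]phenyl}-2-(methoxymethoxy)benzaldehyde oxime
Conditions: NH2OH·HCl (1.5 equiv), pyridine, EtOH/THF, rt to 40 °C
Reagents that add atoms: hydroxylamine hydrochloride, Cl.NO
Why: Oxime condensation; the aldehyde is far more electrophilic than the vinylogous-ester carbonyl of the chromenone, the pyridine buffer protects the acetal, and the E-oxime is the stable isomer of an aryl aldoxime.

Step 10
Reactants: 14 4-(benzyloxy)-3-methoxybenzaldehyde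
Product: 15 1-(benzyloxy)-4-ethynyl-2-methoxybenzene
Conditions: dimethyl (1-diazo-2-oxopropyl)phosphonate, K2CO3, MeOH/THF, rt
Reagents that add atoms: dimethyl (1-diazo-2-oxopropyl)phosphonate, CC(=O)C(=[N+]=[N-])P(=O)(OC)OC
Why: Seyferth–Gilbert homologation in the Ohira–Bestmann variant; methanolysis releases the diazomethylphosphonate anion, olefination gives a diazoalkene, and loss of nitrogen with a 1,2-hydrogen shift gives the terminal alkyne.

Step 11
Reactants: 13 (E)-4,6-bis(benzyloxy)-3-{2-(benzyloxy)-5-[5,7-bis(benzyloxy)-4-oxo-4H-chromen-2-yl]phenyl}-2-(methoxymethoxy)benzaldehyde oxime; 15 1-(benzyloxy)-4-ethynyl-2-methoxybenzene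
Product: 17 5,7-bis(benzyloxy)-2-{4-(benzyloxy)-3-[4,6-bis(benzyloxy)-3-{5-[4-(benzyloxy)-3-methoxyphenyl]isoxazol-3-yl}-2-(methoxymethoxy)phenyl]phenyl}-4H-chromen-4-one, via biaryl nitrile oxide 16 (not isolated)
Conditions: PhI(OAc)2 (1.2 equiv), TFA (10 mol %), 15 (2 equiv), MeOH/CH2Cl2 (1:1), 0 °C, then 40 °C
Reagents that add atoms: none
Why: Ligand exchange of the oxime hydroxyl on iodine, followed by loss of iodobenzene and acetic acid, dehydrogenates 13 to nitrile oxide 16. 16 then adds to 15 in a concerted, asynchronous 1,3-dipolar cycloaddition, in which the dipole carbon bonds to the terminal alkyne carbon (the future flavone C3–C4 bond) and the dipole oxygen bonds to the aryl-bearing carbon. The closest known reaction type is the Huisgen cycloaddition of aryl nitrile oxides to terminal arylalkynes, which gives 3,5-diarylisoxazoles. The isoxazole ring is closed by the intermolecular [3+2] cycloaddition itself, both ring bonds forming in the same step with no separate cyclisation. No stereocentre is formed. The step needs the 3,5-isomer and not the 3,4-isomer; the bulky, doubly ortho-substituted dipole carbon goes to the unsubstituted alkyne terminus, and the larger frontier-orbital coefficient of the electron-rich arylalkyne sits on that same carbon. The step also needs cycloaddition to win over furoxan formation, and the two ortho oxygen substituents of 16 block that dimerisation, so the dipole persists until it meets the excess alkyne. The chromenone C2=C3 bond is a trisubstituted vinylogous ester and a poor dipolarophile, and the temperature is kept low enough to avoid rearrangement of 16 to an isocyanate.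

Step 12
Reactants: 17 5,7-bis(benzyloxy)-2-{4-(benzyloxy)-3-[4,6-bis(benzyloxy)-3-{5-[4-(benzyloxy)-3-methoxyphenyl]isoxazol-3-yl}-2-(methoxymethoxy)phenyl]phenyl}-4H-chromen-4-one
Product: 18 (Z)-3-amino-3-[4,6-bis(benzyloxy)-3-{2-(benzyloxy)-5-[5,7-bis(benzyloxy)-4-oxo-4H-chromen-2-yl]phenyl}-2-(methoxymethoxy)phenyl]-1-[4-(benzyloxy)-3-methoxyphenyl]prop-2-en-1-one
Conditions: Mo(CO)6 (1 equiv), MeCN/H2O (10:1), 80 °C
Reagents that add atoms: none
Why: Reductive N–O cleavage of an isoxazole by zerovalent molybdenum, with water as the proton source; the product is the hydrogen-bonded Z-enaminone, and benzyl ethers, the acetal and the chromenone are inert to this neutral reagent.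

Step 13
Reactants: 18 (Z)-3-amino-3-[4,6-bis(benzyloxy)-3-{2-(benzyloxy)-5-[5,7-bis(benzyloxy)-4-oxo-4H-chromen-2-yl]phenyl}-2-(methoxymethoxy)phenyl]-1-[4-(benzyloxy)-3-methoxyphenyl]prop-2-en-1-one
Product: 20 5,7-bis(benzyloxy)-8-{2-(benzyloxy)-5-[5,7-bis(benzyloxy)-4-oxo-4H-chromen-2-yl]phenyl}-2-[4-(benzyloxy)-3-methoxyphenyl]-4H-chromen-4-one, via free-phenol enaminone 19 (not isolated)
Conditions: 3 M HCl (aq.), MeOH/THF, 60 °C
Reagents that add atoms: water, O
Why: Acetal cleavage followed by cyclodehydration; the freed C8a hydroxyl adds to the aryl ketone carbon, water is lost, and hydrolysis of the C4 iminium puts the carbonyl oxygen in from water and releases ammonia. Only the C8a oxygen is free when the ring closes, so the 8-linked flavone should form.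

Step 14
Reactants: 20 5,7-bis(benzyloxy)-8-{2-(benzyloxy)-5-[5,7-bis(benzyloxy)-4-oxo-4H-chromen-2-yl]phenyl}-2-[4-(benzyloxy)-3-methoxyphenyl]-4H-chromen-4-one
Product: 21 8-[5-(5,7-dihydroxy-4-oxo-4H-chromen-2-yl)-2-hydroxyphenyl]-5,7-dihydroxy-2-(4-hydroxy-3-methoxyphenyl)-4H-chromen-4-one
Conditions: H2 (1 atm), 10% Pd/C, THF/MeOH, rt
Reagents that add atoms: none
Why: Hydrogenolysis of six aryl benzyl ethers; the aryl methyl ether is inert, and the cross-conjugated C2=C3 bonds of the flavones should resist hydrogenation at ambient pressure and temperature.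

## Compound list

1 | 2,4,6-trihydroxybenzaldehyde | O=Cc1c(O)cc(O)cc1O | starting material
2 | 4,6-bis(benzyloxy)-2-hydroxybenzaldehyde | O=Cc1c(O)cc(OCc2ccccc2)cc1OCc1ccccc1 | intermediate
3 | 4,6-bis(benzyloxy)-2-hydroxy-3-iodobenzaldehyde | O=Cc1c(O)c(I)c(OCc2ccccc2)cc1OCc1ccccc1 | intermediate
4 | 4,6-bis(benzyloxy)-3-iodo-2-(methoxymethoxy)benzaldehyde | COCOc1c(I)c(OCc2ccccc2)cc(OCc2ccccc2)c1C=O | intermediate
5 | 2,4,6-trihydroxyacetophenone | CC(=O)c1c(O)cc(O)cc1O | starting material
6 | 1-[2,4-bis(benzyloxy)-6-hydroxyphenyl]ethan-1-one | CC(=O)c1c(O)cc(OCc2ccccc2)cc1OCc1ccccc1 | intermediate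
7 | 4-(benzyloxy)-3-bromobenzaldehyde | O=Cc1ccc(OCc2ccccc2)c(Br)c1 | starting material
8 | (E)-1-[2,4-bis(benzyloxy)-6-hydroxyphenyl]-3-[4-(benzyloxy)-3-bromophenyl]prop-2-en-1-one | O=C(/C=C/c1ccc(OCc2ccccc2)c(Br)c1)c1c(O)cc(OCc2ccccc2)cc1OCc1ccccc1 | intermediate
9 | 5,7-bis(benzyloxy)-2-[4-(benzyloxy)-3-bromophenyl]chroman-4-one (racemic) | O=C1CC(c2ccc(OCc3ccccc3)c(Br)c2)Oc2cc(OCc3ccccc3)cc(OCc3ccccc3)c21 | intermediate
10 | 5,7-bis(benzyloxy)-2-[4-(benzyloxy)-3-bromophenyl]-4H-chromen-4-one | O=c1cc(-c2ccc(OCc3ccccc3)c(Br)c2)oc2cc(OCc3ccccc3)cc(OCc3ccccc3)c12 | intermediate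
11 | 5,7-bis(benzyloxy)-2-[4-(benzyloxy)-3-(4,4,5,5-tetramethyl-1,3,2-dioxaborolan-2-yl)phenyl]-4H-chromen-4-one | CC1(C)OB(c2cc(-c3cc(=O)c4c(OCc5ccccc5)cc(OCc5ccccc5)cc4o3)ccc2OCc2ccccc2)OC1(C)C | intermediate
12 | 4,6-bis(benzyloxy)-3-{2-(benzyloxy)-5-[5,7-bis(benzyloxy)-4-oxo-4H-chromen-2-yl]phenyl}-2-(methoxymethoxy)benzaldehyde | COCOc1c(C=O)c(OCc2ccccc2)cc(OCc2ccccc2)c1-c1cc(-c2cc(=O)c3c(OCc4ccccc4)cc(OCc4ccccc4)cc3o2)ccc1OCc1ccccc1 | intermediate
13 | (E)-oxime of 12 | COCOc1c(/C=N/O)c(OCc2ccccc2)cc(OCc2ccccc2)c1-c1cc(-c2cc(=O)c3c(OCc4ccccc4)cc(OCc4ccccc4)cc3o2)ccc1OCc1ccccc1 | intermediate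
14 | 4-(benzyloxy)-3-methoxybenzaldehyde | COc1cc(C=O)ccc1OCc1ccccc1 | starting material
15 | 1-(benzyloxy)-4-ethynyl-2-methoxybenzene | COc1cc(C#C)ccc1OCc1ccccc1 | intermediate
16 | 4,6-bis(benzyloxy)-3-{2-(benzyloxy)-5-[5,7-bis(benzyloxy)-4-oxo-4H-chromen-2-yl]phenyl}-2-(methoxymethoxy)benzonitrile oxide | COCOc1c(C#[N+][O-])c(OCc2ccccc2)cc(OCc2ccccc2)c1-c1cc(-c2cc(=O)c3c(OCc4ccccc4)cc(OCc4ccccc4)cc3o2)ccc1OCc1ccccc1 | intermediate
17 | 5,7-bis(benzyloxy)-2-{4-(benzyloxy)-3-[4,6-bis(benzyloxy)-3-{5-[4-(benzyloxy)-3-methoxyphenyl]isoxazol-3-yl}-2-(methoxymethoxy)phenyl]phenyl}-4H-chromen-4-one | COCOc1c(-c2cc(-c3ccc(OCc4ccccc4)c(OC)c3)on2)c(OCc2ccccc2)cc(OCc2ccccc2)c1-c1cc(-c2cc(=O)c3c(OCc4ccccc4)cc(OCc4ccccc4)cc3o2)ccc1OCc1ccccc1 | intermediate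
18 | (Z)-3-amino-3-[4,6-bis(benzyloxy)-3-{2-(benzyloxy)-5-[5,7-bis(benzyloxy)-4-oxo-4H-chromen-2-yl]phenyl}-2-(methoxymethoxy)phenyl]-1-[4-(benzyloxy)-3-methoxyphenyl]prop-2-en-1-one | COCOc1c(/C(N)=C/C(=O)c2ccc(OCc3ccccc3)c(OC)c2)c(OCc2ccccc2)cc(OCc2ccccc2)c1-c1cc(-c2cc(=O)c3c(OCc4ccccc4)cc(OCc4ccccc4)cc3o2)ccc1OCc1ccccc1 | intermediate
19 | (Z)-3-amino-3-[4,6-bis(benzyloxy)-3-{2-(benzyloxy)-5-[5,7-bis(benzyloxy)-4-oxo-4H-chromen-2-yl]phenyl}-2-hydroxyphenyl]-1-[4-(benzyloxy)-3-methoxyphenyl]prop-2-en-1-one | Oc1c(/C(N)=C/C(=O)c2ccc(OCc3ccccc3)c(OC)c2)c(OCc2ccccc2)cc(OCc2ccccc2)c1-c1cc(-c2cc(=O)c3c(OCc4ccccc4)cc(OCc4ccccc4)cc3o2)ccc1OCc1ccccc1 | intermediate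
20 | 5,7-bis(benzyloxy)-8-{2-(benzyloxy)-5-[5,7-bis(benzyloxy)-4-oxo-4H-chromen-2-yl]phenyl}-2-[4-(benzyloxy)-3-methoxyphenyl]-4H-chromen-4-one | COc1cc(-c2cc(=O)c3c(OCc4ccccc4)cc(OCc4ccccc4)c(-c4cc(-c5cc(=O)c6c(OCc7ccccc7)cc(OCc7ccccc7)cc6o5)ccc4OCc4ccccc4)c3o2)ccc1OCc1ccccc1 | intermediate
21 | 8-[5-(5,7-dihydroxy-4-oxo-4H-chromen-2-yl)-2-hydroxyphenyl]-5,7-dihydroxy-2-(4-hydroxy-3-methoxyphenyl)-4H-chromen-4-one | COc1cc(-c2cc(=O)c3c(O)cc(O)c(-c4cc(-c5cc(=O)c6c(O)cc(O)cc6o5)ccc4O)c3o2)ccc1O | target

## Step count and risks

Total step count: 14. Longest linear sequence: 10 steps, from 5 through steps 4, 5, 6, 7, 8, 9, 11, 12, 13 and 14.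

**Step 11 (key step).** The cycloaddition of the doubly ortho-substituted dipole may be slow. The nitrile oxide could then decay by addition of methanol or by rearrangement to an isocyanate, or the oxidant could attack the electron-rich rings before the dipole is trapped.
Fallback, from 12 and 15, back at 20: 15 is deprotonated (n-BuLi, THF, −78 °C) and added to the aldehyde of 12. This gives the racemic propargylic alcohol 1-[4,6-bis(benzyloxy)-3-{2-(benzyloxy)-5-[5,7-bis(benzyloxy)-4-oxo-4H-chromen-2-yl]phenyl}-2-(methoxymethoxy)phenyl]-3-[4-(benzyloxy)-3-methoxyphenyl]prop-2-yn-1-ol F1. MnO2 in CH2Cl2 oxidises it to the corresponding prop-2-yn-1-one F2. Methanolic HCl removes the acetal to give the 2-hydroxyaryl ynone F3. Et2NH in EtOH then steers the phenol to 6-endo closure onto the ynone and gives 20. The C3–C4 bond is made by carbonyl addition in place of cycloaddition, and the oxime, isoxazole and N–O cleavage are bypassed.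

**Step 8.** Transmetalation onto the arylpalladium iodide flanked by two ortho substituents may be slow. Protodeboronation of the ortho-benzyloxy boronate in the aqueous base could then overtake the coupling.
Fallback, from 10 and 4, back at 12: 10 is stannylated (Me3SnSnMe3, Pd(PPh3)4, toluene, 100 °C) to 5,7-bis(benzyloxy)-2-[4-(benzyloxy)-3-(trimethylstannyl)phenyl]-4H-chromen-4-one F4. F4 is joined to 4 by a Stille coupling (Pd(PPh3)4, CuI, CsF, DMF, 45 °C). An arylstannane does not suffer base-induced loss of the metal, and the copper/fluoride variant suits hindered partners.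

**Step 2.** The iodinating agent may attack C5, between the two benzyloxy groups, or iodinate twice. Either would misplace the biaryl bond.
Fallback, from 1, back at 3: 1 is iodinated first (I2, NaHCO3, THF/H2O, 0 °C), where C3 and C5 are equivalent by symmetry, to give 2,4,6-trihydroxy-3-iodobenzaldehyde F5. Dibenzylation (BnBr, K2CO3, DMF) should then alkylate the 4-hydroxyl and the unhindered 6-hydroxyl. The chelated hydroxyl wedged between iodine and the formyl group is left, which is 3. The site question is thereby moved from a C-iodination to an O-alkylation governed by steric shielding.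

**Step 13.** Acid may remove the C5 benzyl ether before the ring has closed. That would open a second cyclisation path through the wrong oxygen and scramble the 8- and 6-linkage. Hydrolysis of the hindered C4 iminium may also stall.
Fallback, from 17, back at 20 by way of 19: the acetal is removed at the isoxazole stage under mild acid (pyridinium p-toluenesulfonate, MeOH, 50 °C), where no cyclisation can occur. This gives 5,7-bis(benzyloxy)-2-{4-(benzyloxy)-3-[4,6-bis(benzyloxy)-2-hydroxy-3-{5-[4-(benzyloxy)-3-methoxyphenyl]isoxazol-3-yl}phenyl]phenyl}-4H-chromen-4-one F6, which can be purified and checked. Mo(CO)6 in wet MeCN then gives 19, which should close to 20 in warm acetic acid.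

**Step 14.** Hydrogen may partly saturate the C2=C3 bonds. The hydrogenolysis may also stall as partly debenzylated polyphenols precipitate onto the catalyst.
Fallback, from 20, directly to 21: non-reductive debenzylation with BCl3 and pentamethylbenzene as cation scavenger in CH2Cl2 at −78 °C. This leaves the double bonds untouched and at that temperature should spare the aryl methyl ether. No new compound arises on this path (entry F0).

## Further compounds

F1 | step 11 | 1-[4,6-bis(benzyloxy)-3-{2-(benzyloxy)-5-[5,7-bis(benzyloxy)-4-oxo-4H-chromen-2-yl]phenyl}-2-(methoxymethoxy)phenyl]-3-[4-(benzyloxy)-3-methoxyphenyl]prop-2-yn-1-ol (racemic) | COCOc1c(C(O)C#Cc2ccc(OCc3ccccc3)c(OC)c2)c(OCc2ccccc2)cc(OCc2ccccc2)c1-c1cc(-c2cc(=O)c3c(OCc4ccccc4)cc(OCc4ccccc4)cc3o2)ccc1OCc1ccccc1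
F2 | step 11 | 1-[4,6-bis(benzyloxy)-3-{2-(benzyloxy)-5-[5,7-bis(benzyloxy)-4-oxo-4H-chromen-2-yl]phenyl}-2-(methoxymethoxy)phenyl]-3-[4-(benzyloxy)-3-methoxyphenyl]prop-2-yn-1-one | COCOc1c(C(=O)C#Cc2ccc(OCc3ccccc3)c(OC)c2)c(OCc2ccccc2)cc(OCc2ccccc2)c1-c1cc(-c2cc(=O)c3c(OCc4ccccc4)cc(OCc4ccccc4)cc3o2)ccc1OCc1ccccc1
F3 | step 11 | 1-[4,6-bis(benzyloxy)-3-{2-(benzyloxy)-5-[5,7-bis(benzyloxy)-4-oxo-4H-chromen-2-yl]phenyl}-2-hydroxyphenyl]-3-[4-(benzyloxy)-3-methoxyphenyl]prop-2-yn-1-one | Oc1c(C(=O)C#Cc2ccc(OCc3ccccc3)c(OC)c2)c(OCc2ccccc2)cc(OCc2ccccc2)c1-c1cc(-c2cc(=O)c3c(OCc4ccccc4)cc(OCc4ccccc4)cc3o2)ccc1OCc1ccccc1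
F4 | step 8 | 5,7-bis(benzyloxy)-2-[4-(benzyloxy)-3-(trimethylstannyl)phenyl]-4H-chromen-4-one | C[Sn](C)(C)c1cc(-c2cc(=O)c3c(OCc4ccccc4)cc(OCc4ccccc4)cc3o2)ccc1OCc1ccccc1
F5 | step 2 | 2,4,6-trihydroxy-3-iodobenzaldehyde | O=Cc1c(O)cc(O)c(I)c1O
F6 | step 13 | 5,7-bis(benzyloxy)-2-{4-(benzyloxy)-3-[4,6-bis(benzyloxy)-2-hydroxy-3-{5-[4-(benzyloxy)-3-methoxyphenyl]isoxazol-3-yl}phenyl]phenyl}-4H-chromen-4-one | Oc1c(-c2cc(-c3ccc(OCc4ccccc4)c(OC)c3)on2)c(OCc2ccccc2)cc(OCc2ccccc2)c1-c1cc(-c2cc(=O)c3c(OCc4ccccc4)cc(OCc4ccccc4)cc3o2)ccc1OCc1ccccc1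
F0 | step 14 | none | none
A1 | alternative 1 | 3-ethoxycyclobut-2-en-1-one | CCOC1=CC(=O)C1
A2 | alternative 1 | 2-{4-(benzyloxy)-3-[(triisopropylsilyloxy)ethynyl]phenyl}-1,3-dioxolane | CC(C)[Si](C(C)C)(C(C)C)OC#Cc1cc(C2OCCO2)ccc1OCc1ccccc1
A3 | alternative 1 | 2-[2-(benzyloxy)-5-(1,3-dioxolan-2-yl)phenyl]-5-ethoxy-3-(triisopropylsilyloxy)phenol | CCOc1cc(O)c(-c2cc(C3OCCO3)ccc2OCc2ccccc2)c(O[Si](C(C)C)(C(C)C)C(C)C)c1
A4 | alternative 2 | methyl coumalate (methyl 2-oxo-2H-pyran-5-carboxylate) | COC(=O)C1=COC(=O)C=C1
A5 | alternative 2 | 5,7-bis(benzyloxy)-2-[4-(benzyloxy)-3-methoxyphenyl]-8-[(triisopropylsilyloxy)ethynyl]-4H-chromen-4-one | COc1cc(-c2cc(=O)c3c(OCc4ccccc4)cc(OCc4ccccc4)c(C#CO[Si](C(C)C)(C(C)C)C(C)C)c3o2)ccc1OCc1ccccc1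
A6 | alternative 2 | methyl 3-{5,7-bis(benzyloxy)-2-[4-(benzyloxy)-3-methoxyphenyl]-4-oxo-4H-chromen-8-yl}-4-(triisopropylsilyloxy)benzoate | COc1cc(-c2cc(=O)c3c(OCc4ccccc4)cc(OCc4ccccc4)c(-c4cc(C(=O)OC)ccc4O[Si](C(C)C)(C(C)C)C(C)C)c3o2)ccc1OCc1ccccc1
A7 | alternative 3 | bis(triphenylphosphoranylidene) diester: 2-[4-(benzyloxy)-3-methoxybenzoyloxy]-4,6-bis(benzyloxy)-3-(triphenylphosphoranylideneacetyl)phenyl ring bonded at C1 to C3 of a 4-(benzyloxy)benzoate whose ester oxygen sits on a 3,5-bis(benzyloxy)-2-(triphenylphosphoranylideneacetyl)phenyl ring | COc1cc(C(=O)Oc2c(C(=O)C=P(c3ccccc3)(c3ccccc3)c3ccccc3)c(OCc3ccccc3)cc(OCc3ccccc3)c2-c2cc(C(=O)Oc3cc(OCc4ccccc4)cc(OCc4ccccc4)c3C(=O)C=P(c3ccccc3)(c3ccccc3)c3ccccc3)ccc2OCc2ccccc2)ccc1OCc1ccccc1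
A8 | alternative 3 | hexa-O-benzyl ether of the target (identical with 20) | COc1cc(-c2cc(=O)c3c(OCc4ccccc4)cc(OCc4ccccc4)c(-c4cc(-c5cc(=O)c6c(OCc7ccccc7)cc(OCc7ccccc7)cc6o5)ccc4OCc4ccccc4)c3o2)ccc1OCc1ccccc1
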